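**Retrosynthetic overview**
1. Last bonds: acylation of the C3 hydroxyl with the O‑silylated (2R,3S)‑chlorohydrin acid, then global desilylation. The acid comes from Sharpless epoxidation of (E)‑2‑methylbut‑2‑en‑1‑ol and HCl opening of the glycidic ester.
2. Ring A oxygens (3β‑O, 4α‑OAc) come from the C3=C4 alkene of a trans‑decalin: α‑face dihydroxylation, C3 oxidation, acetylation, axial hydride reduction.
3. Ring B is formed second: the C7–C8 bond is made by Rh‑catalysed aldehyde C–H activation (6‑endo trans‑hydroacylation of the alkyne), which gives the 7‑substituted enone directly.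
4. The C5–C6 bond is made by Cu‑catalysed anti‑SN2' allyl–alkynyl coupling of a ring A allylic phosphate with silylated 2‑methylbut‑3‑yn‑2‑ol; C5 is set from the C3 carbinol (CBS reduction).
5. Ring A is formed first, by organocatalytic Michael/aldol annulation of 2‑methylpent‑4‑enal with pent‑1‑en‑3‑one, which sets C10.

Assumption: the SMILES is read as the (1S,2S,4aR,8aR) decalin (eudesmane 3β‑acyloxy, 4α‑acetoxy, 5α‑H, 10β‑Me) with a (2R,3S) acyl group; catalyst antipodes are quoted from the usual models and are swapped if the observed sense is opposite.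

Eudesmane numbering (C1–C15) is used in the "Why" lines.

**Step 1**
Reactants: 1 2‑methylpent‑4‑enal (racemic); 2 pent‑1‑en‑3‑one
Product: 4 (4R)‑2,4‑dimethyl‑4‑(prop‑2‑en‑1‑yl)cyclohex‑2‑en‑1‑one, via keto aldehyde 3 (not isolated)
Conditions: (S)‑N‑(4‑dodecylphenylsulfonyl)prolinamide (20 mol%), BnNH2 (1 equiv), 4 Å MS, ClCH2CH2Cl, rt, 72 h
Reagents that add atoms: none
Why: Enamine‑mediated asymmetric Michael addition of the α‑branched aldehyde to the vinyl ketone followed by intramolecular aldol condensation (organocatalytic Robinson‑type annulation); face‑selective attack of the catalyst‑bound enamine sets the quaternary C10 as R, and only the ethyl‑side enol can close a six‑membered ring.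

**Step 2**
Reactants: 4 (4R)‑2,4‑dimethyl‑4‑(prop‑2‑en‑1‑yl)cyclohex‑2‑en‑1‑one
Product: 6 (4R)‑4‑(2,2‑dimethoxyethyl)‑2,4‑dimethylcyclohex‑2‑en‑1‑one, via aldehyde 5 (not isolated)
Conditions: O3, CH2Cl2/MeOH, −78 °C, Sudan Red 7B end point; Me2S; then HC(OMe)3, CeCl3·7H2O (cat.), MeOH, rt
Reagents that add atoms: ozone O=[O+][O-] (carbonyl O of 5); trimethyl orthoformate COC(OC)OC (both OMe of 6)
Why: Ozonolysis is far faster at the isolated terminal alkene than at the enone alkene, and cerium‑catalysed acetalisation takes the aldehyde but not the conjugated ketone; C10 is untouched.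

**Step 3**
Reactants: 6 (4R)‑4‑(2,2‑dimethoxyethyl)‑2,4‑dimethylcyclohex‑2‑en‑1‑one
Product: 7 (1R,4R)‑4‑(2,2‑dimethoxyethyl)‑2,4‑dimethylcyclohex‑2‑en‑1‑ol
Conditions: (S)‑Me‑CBS (20 mol%), BH3·SMe2 (0.7 equiv), THF, −20 °C; MeOH quench
Reagents that add atoms: none
Why: Corey–Bakshi–Shibata reduction; with the α‑methyl enone side as the large group the (S)‑catalyst delivers hydride to the β face and gives the 3α (1R) allylic alcohol under catalyst control, since the remote C10 centre exerts little bias.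

**Step 4**
Reactants: 7 (1R,4R)‑4‑(2,2‑dimethoxyethyl)‑2,4‑dimethylcyclohex‑2‑en‑1‑ol
Product: 8 diethyl (1R,4R)‑4‑(2,2‑dimethoxyethyl)‑2,4‑dimethylcyclohex‑2‑en‑1‑yl phosphate
Conditions: ClP(O)(OEt)2, Et3N, DMAP (cat.), CH2Cl2, 0 °C
Reagents that add atoms: diethyl chlorophosphate CCOP(=O)(Cl)OCC
Why: O‑phosphorylation of the allylic alcohol with retention at the carbinol carbon gives the leaving group for the allylic substitution.

**Step 5**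
Reactants: 9 2‑methylbut‑3‑yn‑2‑ol
Product: 10 triethyl[(2‑methylbut‑3‑yn‑2‑yl)oxy]silane
Conditions: TESOTf, 2,6‑lutidine, CH2Cl2, 0 °C
Reagents that add atoms: triethylsilyl trifluoromethanesulfonate CC[Si](CC)(CC)OS(=O)(=O)C(F)(F)F
Why: Silyl triflate/lutidine silylation caps the tertiary propargylic alcohol so that it survives alane formation and stays distinguishable from the C4 hydroxyl at the later acetylation.

**Step 6**
Reactants: 8 diethyl (1R,4R)‑4‑(2,2‑dimethoxyethyl)‑2,4‑dimethylcyclohex‑2‑en‑1‑yl phosphate; 10 triethyl[(2‑methylbut‑3‑yn‑2‑yl)oxy]silane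
Product: 12 triethyl({4‑[(1R,6R)‑6‑(2,2‑dimethoxyethyl)‑2,6‑dimethylcyclohex‑2‑en‑1‑yl]‑2‑methylbut‑3‑yn‑2‑yl}oxy)silane, via alkynylalane 11 (not isolated)
Conditions: 10, DIBAL‑H (1.0 equiv), Et3N (5 mol%), hexane/THF, 22–50 °C; then 8, SIMesCuCl (5 mol%), THF, −15 °C to rt
Reagents that add atoms: none
Why: Copper‑catalysed SN2' allylic substitution (allyl–alkynyl coupling) of the allylic phosphate by the alkynylaluminium; the NHC–copper alkynyl attacks the γ carbon anti to the α‑oriented phosphate, so the alkyne enters C5 from the β face, cis to the C10 methyl and trans to the C9 arm.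

**Step 7**
Reactants: 12 triethyl({4‑[(1R,6R)‑6‑(2,2‑dimethoxyethyl)‑2,6‑dimethylcyclohex‑2‑en‑1‑yl]‑2‑methylbut‑3‑yn‑2‑yl}oxy)silane
Product: 13 2‑[(1R,2R)‑1,3‑dimethyl‑2‑{3‑methyl‑3‑[(triethylsilyl)oxy]but‑1‑yn‑1‑yl}cyclohex‑3‑en‑1‑yl]acetaldehyde
Conditions: LiBF4, MeCN/H2O (98:2), rt
Reagents that add atoms: water O
Why: Mild Lewis‑acid hydrolysis of the dimethyl acetal to the aldehyde; the tertiary triethylsilyl ether and both stereocentres are untouched.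

**Step 8**
Reactants: 13 2‑[(1R,2R)‑1,3‑dimethyl‑2‑{3‑methyl‑3‑[(triethylsilyl)oxy]but‑1‑yn‑1‑yl}cyclohex‑3‑en‑1‑yl]acetaldehyde
Product: 14 (4aR,8aR)‑5,8a‑dimethyl‑3‑{2‑[(triethylsilyl)oxy]propan‑2‑yl}‑4a,7,8,8a‑tetrahydronaphthalen‑2(1H)‑one
Conditions: [Rh(dppe)]2(BF4)2 (5 mol%), acetone, 25–50 °C
Reagents that add atoms: none
Why: Proposed new method: Rh(I)‑catalysed 6‑endo trans‑hydroacylation of a 5‑alkynal – oxidative addition of the aldehyde C–H bond to cationic Rh(I)/dppe gives an acyl–Rh(III)–hydride held at the alkyne, hydride passes to the proximal alkyne carbon C6 and, after η2‑vinyl (metallacyclopropene) isomerisation, Rh sits on C7 anti to that hydrogen, so the seven‑membered acyl(alkenyl)rhodacycle can reductively eliminate the C7–C8 bond and close ring B as the 2‑substituted cyclohex‑2‑enone; the usual 5‑exo cis pathway of 5‑alkynals would here have to give a strained trans‑fused hydrindanone with an exocyclic alkene next to the ring fusion, which biases this rigid trans‑1,2‑disubstituted substrate towards the endo mode; no stereocentre is formed and C5 and C10 are carried through; the closest known reaction type is the Rh(I)/dppe‑catalysed trans‑hydroacylation of 4‑alkynals to cyclopent‑2‑enones.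

**Step 9**
Reactants: 14 (4aR,8aR)‑5,8a‑dimethyl‑3‑{2‑[(triethylsilyl)oxy]propan‑2‑yl}‑4a,7,8,8a‑tetrahydronaphthalen‑2(1H)‑one
Product: 15 (4aR,5S,6R,8aR)‑5,6‑dihydroxy‑5,8a‑dimethyl‑3‑{2‑[(triethylsilyl)oxy]propan‑2‑yl}‑4a,5,6,7,8,8a‑hexahydronaphthalen‑2(1H)‑one
Conditions: OsO4 (2 mol%), NMO (1.3 equiv), acetone/H2O (8:1), 0 °C to rt
Reagents that add atoms: N‑methylmorpholine N‑oxide C[N+]1([O-])CCOCC1; water O
Why: Upjohn dihydroxylation; osmium tetroxide takes the electron‑rich trisubstituted C3=C4 alkene over the electron‑poor enone and adds from the α face, anti to the axial C10 methyl, giving the 3α,4α‑diol with C4 (4α‑O, 4β‑Me) as in the target.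

**Step 10**
Reactants: 15 (4aR,5S,6R,8aR)‑5,6‑dihydroxy‑5,8a‑dimethyl‑3‑{2‑[(triethylsilyl)oxy]propan‑2‑yl}‑4a,5,6,7,8,8a‑hexahydronaphthalen‑2(1H)‑one
Product: 16 (4aR,5S,8aR)‑5‑hydroxy‑5,8a‑dimethyl‑3‑{2‑[(triethylsilyl)oxy]propan‑2‑yl}‑4a,5,8,8a‑tetrahydronaphthalene‑2,6(1H,7H)‑dione
Conditions: IBX (1.5 equiv), DMSO, rt
Reagents that add atoms: none
Why: IBX oxidises the secondary axial C3 alcohol of the 1,2‑diol to the ketone without glycol cleavage and leaves the tertiary C4 alcohol.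

**Step 11**
Reactants: 16 (4aR,5S,8aR)‑5‑hydroxy‑5,8a‑dimethyl‑3‑{2‑[(triethylsilyl)oxy]propan‑2‑yl}‑4a,5,8,8a‑tetrahydronaphthalene‑2,6(1H,7H)‑dione
Product: 17 (1S,4aR,8aR)‑1,4a‑dimethyl‑2,6‑dioxo‑7‑{2‑[(triethylsilyl)oxy]propan‑2‑yl}‑1,2,3,4,4a,5,6,8a‑octahydronaphthalen‑1‑yl acetate
Conditions: Ac2O, DMAP (1 equiv), Et3N, CH2Cl2, 40 °C
Reagents that add atoms: acetic anhydride CC(=O)OC(C)=O
Why: DMAP‑catalysed acetylation of the only free hydroxyl, the tertiary α‑ketol OH at C4, with retention; the C11 oxygen is silyl protected.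

**Step 12**
Reactants: 17 (1S,4aR,8aR)‑1,4a‑dimethyl‑2,6‑dioxo‑7‑{2‑[(triethylsilyl)oxy]propan‑2‑yl}‑1,2,3,4,4a,5,6,8a‑octahydronaphthalen‑1‑yl acetate
Product: 18 (1S,2S,4aR,8aR)‑2‑hydroxy‑1,4a‑dimethyl‑6‑oxo‑7‑{2‑[(triethylsilyl)oxy]propan‑2‑yl}‑1,2,3,4,4a,5,6,8a‑octahydronaphthalen‑1‑yl acetate
Conditions: NaBH4 (1.0 equiv), MeOH/CH2Cl2, −78 to −40 °C; AcOH quench at −40 °C
Reagents that add atoms: none
Why: The saturated α‑acetoxy ketone is reduced in preference to the hindered conjugated C8 ketone, and axial hydride attack from the α face (equatorial approach is hindered by the adjacent axial 4β‑methyl) gives the equatorial 3β (S) alcohol; the cold acidic quench limits acetyl migration.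

**Step 13**
Reactants: 19 (2E)‑2‑methylbut‑2‑en‑1‑ol
Product: 20 [(2R,3R)‑2,3‑dimethyloxiran‑2‑yl]methanol
Conditions: Ti(OiPr)4 (10 mol%), D‑(−)‑DIPT (12 mol%), t‑BuOOH (2 equiv), 4 Å MS, CH2Cl2, −20 °C
Reagents that add atoms: tert‑butyl hydroperoxide CC(C)(C)OO
Why: Sharpless asymmetric epoxidation; the D‑(−)‑tartrate catalyst delivers oxygen to the face that gives the (2R,3R)‑epoxy alcohol, and the E geometry is carried into the trans epoxide.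

**Step 14**
Reactants: 20 [(2R,3R)‑2,3‑dimethyloxiran‑2‑yl]methanol
Product: 21 (2S,3R)‑2,3‑dimethyloxirane‑2‑carboxylic acid
Conditions: RuCl3·xH2O (2 mol%), NaIO4 (3 equiv), CCl4/MeCN/H2O, rt
Reagents that add atoms: water O; sodium periodate [Na+].[O-]I(=O)(=O)=O
Why: Catalytic ruthenium tetroxide oxidation of the primary alcohol to the acid through the aldehyde hydrate leaves the epoxide and both stereocentres intact (the descriptor at C2 changes only by priority).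

**Step 15**
Reactants: 21 (2S,3R)‑2,3‑dimethyloxirane‑2‑carboxylic acid
Product: 22 benzyl (2S,3R)‑2,3‑dimethyloxirane‑2‑carboxylate
Conditions: BnBr, K2CO3, DMF, rt
Reagents that add atoms: benzyl bromide BrCc1ccccc1
Why: Carboxylate O‑alkylation gives an ester that can be purified by chromatography and later cleaved under neutral conditions.

**Step 16**
Reactants: 22 benzyl (2S,3R)‑2,3‑dimethyloxirane‑2‑carboxylate
Product: 23 benzyl (2R,3S)‑3‑chloro‑2‑hydroxy‑2‑methylbutanoate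
Conditions: HCl (4 M in 1,4‑dioxane, 1.2 equiv), CH2Cl2, 0 °C
Reagents that add atoms: hydrogen chloride Cl
Why: Acid‑mediated opening of the glycidic ester; chloride attacks C3 by SN2 with inversion because the ester deactivates the fully substituted C2, which gives the (2R,3S) chlorohydrin.

**Step 17**
Reactants: 23 benzyl (2R,3S)‑3‑chloro‑2‑hydroxy‑2‑methylbutanoate
Product: 24 benzyl (2R,3S)‑3‑chloro‑2‑methyl‑2‑[(triethylsilyl)oxy]butanoate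
Conditions: TESOTf, 2,6‑lutidine, CH2Cl2, 0 °C
Reagents that add atoms: triethylsilyl trifluoromethanesulfonate CC[Si](CC)(CC)OS(=O)(=O)C(F)(F)F
Why: Silylation of the tertiary alcohol prevents self‑acylation and epoxide re‑closure during the later activation and coupling.

**Step 18**
Reactants: 24 benzyl (2R,3S)‑3‑chloro‑2‑methyl‑2‑[(triethylsilyl)oxy]butanoate
Product: 25 (2R,3S)‑3‑chloro‑2‑methyl‑2‑[(triethylsilyl)oxy]butanoic acid
Conditions: H2 (1 atm), 10% Pd/C, EtOAc, rt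
Reagents that add atoms: none
Why: Hydrogenolysis of the benzyl ester under neutral conditions, which the secondary alkyl chloride and the silyl ether tolerate.

**Step 19**
Reactants: 18 (1S,2S,4aR,8aR)‑2‑hydroxy‑1,4a‑dimethyl‑6‑oxo‑7‑{2‑[(triethylsilyl)oxy]propan‑2‑yl}‑1,2,3,4,4a,5,6,8a‑octahydronaphthalen‑1‑yl acetate; 25 (2R,3S)‑3‑chloro‑2‑methyl‑2‑[(triethylsilyl)oxy]butanoic acid
Product: 27 (1S,2S,4aR,8aR)‑1‑(acetyloxy)‑1,4a‑dimethyl‑6‑oxo‑7‑{2‑[(triethylsilyl)oxy]propan‑2‑yl}‑1,2,3,4,4a,5,6,8a‑octahydronaphthalen‑2‑yl (2R,3S)‑3‑chloro‑2‑methyl‑2‑[(triethylsilyl)oxy]butanoate, via mixed anhydride 26 (not isolated)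
Conditions: 25, 2,4,6‑Cl3C6H2COCl, Et3N, toluene, rt; then 18, DMAP (2 equiv), toluene, 50 °C
Reagents that add atoms: none
Why: Yamaguchi esterification; the mixed anhydride acylates the only free hydroxyl (the equatorial 3β‑OH) with retention at C3 and at both side‑chain centres.

**Step 20**
Reactants: 27 (1S,2S,4aR,8aR)‑1‑(acetyloxy)‑1,4a‑dimethyl‑6‑oxo‑7‑{2‑[(triethylsilyl)oxy]propan‑2‑yl}‑1,2,3,4,4a,5,6,8a‑octahydronaphthalen‑2‑yl (2R,3S)‑3‑chloro‑2‑methyl‑2‑[(triethylsilyl)oxy]butanoate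
Product: 28 (1S,2S,4aR,8aR)‑1‑(acetyloxy)‑7‑(2‑hydroxypropan‑2‑yl)‑1,4a‑dimethyl‑6‑oxo‑1,2,3,4,4a,5,6,8a‑octahydronaphthalen‑2‑yl (2R,3S)‑3‑chloro‑2‑hydroxy‑2‑methylbutanoate (CNP0119872.1)
Conditions: HF·pyridine, THF/pyridine, 0 °C to rt
Reagents that add atoms: none
Why: Fluoride cleavage of both tertiary triethylsilyl ethers under buffered conditions leaves the tertiary acetate, the ester, the chloride and the enone untouched.

**Compound list**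
1 | 2‑methylpent‑4‑enal (racemic) | C=CCC(C)C=O | starting material
2 | pent‑1‑en‑3‑one | CCC(=O)C=C | starting material
3 | (2R)‑2‑methyl‑5‑oxo‑2‑(prop‑2‑en‑1‑yl)heptanal | CCC(=O)CC[C@](C)(CC=C)C=O | intermediate (not isolated)
4 | (4R)‑2,4‑dimethyl‑4‑(prop‑2‑en‑1‑yl)cyclohex‑2‑en‑1‑one | CC1=C[C@@](C)(CC=C)CCC1=O | intermediate
5 | 2‑[(1R)‑1,3‑dimethyl‑4‑oxocyclohex‑2‑en‑1‑yl]acetaldehyde | CC1=C[C@@](C)(CC=O)CCC1=O | intermediate (not isolated)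
6 | (4R)‑4‑(2,2‑dimethoxyethyl)‑2,4‑dimethylcyclohex‑2‑en‑1‑one | CC1=C[C@@](C)(CC(OC)OC)CCC1=O | intermediate
7 | (1R,4R)‑4‑(2,2‑dimethoxyethyl)‑2,4‑dimethylcyclohex‑2‑en‑1‑ol | CC1=C[C@@](C)(CC(OC)OC)CC[C@H]1O | intermediate
8 | diethyl (1R,4R)‑4‑(2,2‑dimethoxyethyl)‑2,4‑dimethylcyclohex‑2‑en‑1‑yl phosphate | CC1=C[C@@](C)(CC(OC)OC)CC[C@H]1OP(=O)(OCC)OCC | intermediate
9 | 2‑methylbut‑3‑yn‑2‑ol | CC(C)(O)C#C | starting material
10 | triethyl[(2‑methylbut‑3‑yn‑2‑yl)oxy]silane | CC[Si](CC)(CC)OC(C)(C)C#C | intermediate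
11 | bis(2‑methylpropyl){3‑methyl‑3‑[(triethylsilyl)oxy]but‑1‑yn‑1‑yl}alumane | CC(C)C[Al](CC(C)C)C#CC(C)(C)O[Si](CC)(CC)CC | intermediate (not isolated)
12 | triethyl({4‑[(1R,6R)‑6‑(2,2‑dimethoxyethyl)‑2,6‑dimethylcyclohex‑2‑en‑1‑yl]‑2‑methylbut‑3‑yn‑2‑yl}oxy)silane | CC[Si](CC)(CC)OC(C)(C)C#C[C@H]1C(C)=CCC[C@]1(C)CC(OC)OC | intermediate
13 | 2‑[(1R,2R)‑1,3‑dimethyl‑2‑{3‑methyl‑3‑[(triethylsilyl)oxy]but‑1‑yn‑1‑yl}cyclohex‑3‑en‑1‑yl]acetaldehyde | CC[Si](CC)(CC)OC(C)(C)C#C[C@H]1C(C)=CCC[C@]1(C)CC=O | intermediate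
14 | (4aR,8aR)‑5,8a‑dimethyl‑3‑{2‑[(triethylsilyl)oxy]propan‑2‑yl}‑4a,7,8,8a‑tetrahydronaphthalen‑2(1H)‑one | CC1=CCC[C@]2(C)CC(=O)C(C(C)(C)O[Si](CC)(CC)CC)=C[C@H]21 | intermediate
15 | (4aR,5S,6R,8aR)‑5,6‑dihydroxy‑5,8a‑dimethyl‑3‑{2‑[(triethylsilyl)oxy]propan‑2‑yl}‑4a,5,6,7,8,8a‑hexahydronaphthalen‑2(1H)‑one | C[C@@]1(O)[C@H](O)CC[C@]2(C)CC(=O)C(C(C)(C)O[Si](CC)(CC)CC)=C[C@H]21 | intermediate
16 | (4aR,5S,8aR)‑5‑hydroxy‑5,8a‑dimethyl‑3‑{2‑[(triethylsilyl)oxy]propan‑2‑yl}‑4a,5,8,8a‑tetrahydronaphthalene‑2,6(1H,7H)‑dione | C[C@@]1(O)C(=O)CC[C@]2(C)CC(=O)C(C(C)(C)O[Si](CC)(CC)CC)=C[C@H]21 | intermediate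
17 | (1S,4aR,8aR)‑1,4a‑dimethyl‑2,6‑dioxo‑7‑{2‑[(triethylsilyl)oxy]propan‑2‑yl}‑1,2,3,4,4a,5,6,8a‑octahydronaphthalen‑1‑yl acetate | CC(=O)O[C@]1(C)C(=O)CC[C@]2(C)CC(=O)C(C(C)(C)O[Si](CC)(CC)CC)=C[C@H]21 | intermediate
18 | (1S,2S,4aR,8aR)‑2‑hydroxy‑1,4a‑dimethyl‑6‑oxo‑7‑{2‑[(triethylsilyl)oxy]propan‑2‑yl}‑1,2,3,4,4a,5,6,8a‑octahydronaphthalen‑1‑yl acetate | CC(=O)O[C@]1(C)[C@@H](O)CC[C@]2(C)CC(=O)C(C(C)(C)O[Si](CC)(CC)CC)=C[C@H]21 | intermediate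
19 | (2E)‑2‑methylbut‑2‑en‑1‑ol | C/C=C(\C)CO | starting material
20 | [(2R,3R)‑2,3‑dimethyloxiran‑2‑yl]methanol | C[C@H]1O[C@]1(C)CO | intermediate
21 | (2S,3R)‑2,3‑dimethyloxirane‑2‑carboxylic acid | C[C@H]1O[C@]1(C)C(=O)O | intermediate
22 | benzyl (2S,3R)‑2,3‑dimethyloxirane‑2‑carboxylate | C[C@H]1O[C@]1(C)C(=O)OCc1ccccc1 | intermediate
23 | benzyl (2R,3S)‑3‑chloro‑2‑hydroxy‑2‑methylbutanoate | O=C(OCc1ccccc1)[C@@](C)(O)[C@H](C)Cl | intermediate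
24 | benzyl (2R,3S)‑3‑chloro‑2‑methyl‑2‑[(triethylsilyl)oxy]butanoate | O=C(OCc1ccccc1)[C@@](C)(O[Si](CC)(CC)CC)[C@H](C)Cl | intermediate
25 | (2R,3S)‑3‑chloro‑2‑methyl‑2‑[(triethylsilyl)oxy]butanoic acid | OC(=O)[C@@](C)(O[Si](CC)(CC)CC)[C@H](C)Cl | intermediate
26 | (2R,3S)‑3‑chloro‑2‑methyl‑2‑[(triethylsilyl)oxy]butanoic 2,4,6‑trichlorobenzoic anhydride | O=C(OC(=O)c1c(Cl)cc(Cl)cc1Cl)[C@@](C)(O[Si](CC)(CC)CC)[C@H](C)Cl | intermediate (not isolated)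
27 | (1S,2S,4aR,8aR)‑1‑(acetyloxy)‑1,4a‑dimethyl‑6‑oxo‑7‑{2‑[(triethylsilyl)oxy]propan‑2‑yl}‑1,2,3,4,4a,5,6,8a‑octahydronaphthalen‑2‑yl (2R,3S)‑3‑chloro‑2‑methyl‑2‑[(triethylsilyl)oxy]butanoate | CC(=O)O[C@]1(C)[C@@H](OC(=O)[C@@](C)(O[Si](CC)(CC)CC)[C@H](C)Cl)CC[C@]2(C)CC(=O)C(C(C)(C)O[Si](CC)(CC)CC)=C[C@H]21 | intermediate
28 | (1S,2S,4aR,8aR)‑1‑(acetyloxy)‑7‑(2‑hydroxypropan‑2‑yl)‑1,4a‑dimethyl‑6‑oxo‑1,2,3,4,4a,5,6,8a‑octahydronaphthalen‑2‑yl (2R,3S)‑3‑chloro‑2‑hydroxy‑2‑methylbutanoate | CC(=O)O[C@]1(C)[C@@H](OC(=O)[C@@](C)(O)[C@H](C)Cl)CC[C@]2(C)CC(=O)C(C(C)(C)O)=C[C@H]21 | target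

**Totals**
Total step count: 20.
Longest linear sequence: 13 steps (steps 1, 2, 3, 4, 6, 7, 8, 9, 10, 11, 12, 19, 20), which is 0.65 of the total. The side‑chain acid (steps 13–18) and the alkyne (step 5) are made in parallel.

**Steps most likely to fail and their fallbacks**

Step 6 (Cu‑catalysed SN2' alkynylation). The γ carbon lies next to the quaternary C10, so direct SN2 attack at C3 or elimination may compete. The fallback uses known chemistry, sets out from 6 and comes back at 12. Ketone 6 is reduced with the antipodal (R)‑Me‑CBS catalyst to (1S,4R)‑4‑(2,2‑dimethoxyethyl)‑2,4‑dimethylcyclohex‑2‑en‑1‑ol F1. This is alkylated (KH, Bu3SnCH2I, THF) to tributyl({[(1S,4R)‑4‑(2,2‑dimethoxyethyl)‑2,4‑dimethylcyclohex‑2‑en‑1‑yl]oxy}methyl)stannane F2. A [2,3]‑Wittig–Still rearrangement (n‑BuLi, THF, −78 °C) then moves the CH2O unit suprafacially from the 3β oxygen to the β face of C5 and gives [(1R,6R)‑6‑(2,2‑dimethoxyethyl)‑2,6‑dimethylcyclohex‑2‑en‑1‑yl]methanol F3. Dess–Martin oxidation gives (1R,6R)‑6‑(2,2‑dimethoxyethyl)‑2,6‑dimethylcyclohex‑2‑ene‑1‑carbaldehyde F4, which is kept cold to avoid conjugation. Corey–Fuchs olefination (CBr4, PPh3, CH2Cl2, 0 °C) gives (3R,4R)‑3‑(2,2‑dibromoethenyl)‑4‑(2,2‑dimethoxyethyl)‑2,4‑dimethylcyclohex‑1‑ene F5. Treatment with n‑BuLi (2.1 equiv, −78 °C), then acetone, then TESOTf in the same flask gives 12.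

Step 8 (the proposed Rh‑catalysed 6‑endo trans‑hydroacylation). It may instead give the 5‑exo alkylidene cyclopentanone or decarbonylate. The fallback uses known chemistry only, sets out from 12 and comes back at 14.
- TBAF gives 4‑[(1R,6R)‑6‑(2,2‑dimethoxyethyl)‑2,6‑dimethylcyclohex‑2‑en‑1‑yl]‑2‑methylbut‑3‑yn‑2‑ol F6.
- Hydroxyl‑directed ruthenium‑catalysed trans‑hydrostannation ([Cp*RuCl]4, Bu3SnH, CH2Cl2) puts tin on the carbon next to the carbinol and hydrogen anti to it, giving (3Z)‑4‑[(1R,6R)‑6‑(2,2‑dimethoxyethyl)‑2,6‑dimethylcyclohex‑2‑en‑1‑yl]‑2‑methyl‑3‑(tributylstannyl)but‑3‑en‑2‑ol F7.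
- Iododestannylation (I2, CH2Cl2, 0 °C) gives (3Z)‑4‑[(1R,6R)‑6‑(2,2‑dimethoxyethyl)‑2,6‑dimethylcyclohex‑2‑en‑1‑yl]‑3‑iodo‑2‑methylbut‑3‑en‑2‑ol F8.
- Acetal hydrolysis (LiBF4, wet MeCN) gives 2‑[(1R,2R)‑2‑[(1Z)‑3‑hydroxy‑2‑iodo‑3‑methylbut‑1‑en‑1‑yl]‑1,3‑dimethylcyclohex‑3‑en‑1‑yl]acetaldehyde F9.
- Intramolecular Nozaki–Hiyama–Kishi coupling (CrCl2, NiCl2 cat., DMSO) closes ring B as (4aR,8aR)‑3‑(2‑hydroxypropan‑2‑yl)‑5,8a‑dimethyl‑1,2,4a,7,8,8a‑hexahydronaphthalen‑2‑ol F10 (both C2 epimers).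
- MnO2 oxidises the secondary allylic alcohol to (4aR,8aR)‑3‑(2‑hydroxypropan‑2‑yl)‑5,8a‑dimethyl‑4a,7,8,8a‑tetrahydronaphthalen‑2(1H)‑one F11.
- TESOTf/2,6‑lutidine then gives 14.

Step 19 (esterification). A hindered equatorial alcohol next to the quaternary C4 must be joined to an α‑quaternary acid, and the neighbouring acetate may migrate. The fallback sets out from 18 and comes back at the target 28. Alcohol 18 is acylated under the same Yamaguchi conditions with the much smaller epoxy acid 21 from the side‑chain branch, giving (1S,2S,4aR,8aR)‑1‑(acetyloxy)‑1,4a‑dimethyl‑6‑oxo‑7‑{2‑[(triethylsilyl)oxy]propan‑2‑yl}‑1,2,3,4,4a,5,6,8a‑octahydronaphthalen‑2‑yl (2S,3R)‑2,3‑dimethyloxirane‑2‑carboxylate F12. Treatment with HCl (4 M in dioxane) in CH2Cl2 at 0 °C opens the glycidic ester at C3' with inversion, as in step 16, and cleaves the C11 silyl ether in the same operation, giving 28.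

**Further compounds**
F1 | step 6 | (1S,4R)‑4‑(2,2‑dimethoxyethyl)‑2,4‑dimethylcyclohex‑2‑en‑1‑ol | CC1=C[C@@](C)(CC(OC)OC)CC[C@@H]1O
F2 | step 6 | tributyl({[(1S,4R)‑4‑(2,2‑dimethoxyethyl)‑2,4‑dimethylcyclohex‑2‑en‑1‑yl]oxy}methyl)stannane | CC1=C[C@@](C)(CC(OC)OC)CC[C@@H]1OC[Sn](CCCC)(CCCC)CCCC
F3 | step 6 | [(1R,6R)‑6‑(2,2‑dimethoxyethyl)‑2,6‑dimethylcyclohex‑2‑en‑1‑yl]methanol | OC[C@H]1C(C)=CCC[C@]1(C)CC(OC)OC
F4 | step 6 | (1R,6R)‑6‑(2,2‑dimethoxyethyl)‑2,6‑dimethylcyclohex‑2‑ene‑1‑carbaldehyde | O=C[C@H]1C(C)=CCC[C@]1(C)CC(OC)OC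
F5 | step 6 | (3R,4R)‑3‑(2,2‑dibromoethenyl)‑4‑(2,2‑dimethoxyethyl)‑2,4‑dimethylcyclohex‑1‑ene | BrC(Br)=C[C@H]1C(C)=CCC[C@]1(C)CC(OC)OC
F6 | step 8 | 4‑[(1R,6R)‑6‑(2,2‑dimethoxyethyl)‑2,6‑dimethylcyclohex‑2‑en‑1‑yl]‑2‑methylbut‑3‑yn‑2‑ol | CC(C)(O)C#C[C@H]1C(C)=CCC[C@]1(C)CC(OC)OC
F7 | step 8 | (3Z)‑4‑[(1R,6R)‑6‑(2,2‑dimethoxyethyl)‑2,6‑dimethylcyclohex‑2‑en‑1‑yl]‑2‑methyl‑3‑(tributylstannyl)but‑3‑en‑2‑ol | CC(C)(O)/C(=C/[C@H]1C(C)=CCC[C@]1(C)CC(OC)OC)[Sn](CCCC)(CCCC)CCCC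
F8 | step 8 | (3Z)‑4‑[(1R,6R)‑6‑(2,2‑dimethoxyethyl)‑2,6‑dimethylcyclohex‑2‑en‑1‑yl]‑3‑iodo‑2‑methylbut‑3‑en‑2‑ol | CC(C)(O)/C(I)=C/[C@H]1C(C)=CCC[C@]1(C)CC(OC)OC
F9 | step 8 | 2‑[(1R,2R)‑2‑[(1Z)‑3‑hydroxy‑2‑iodo‑3‑methylbut‑1‑en‑1‑yl]‑1,3‑dimethylcyclohex‑3‑en‑1‑yl]acetaldehyde | CC(C)(O)/C(I)=C/[C@H]1C(C)=CCC[C@]1(C)CC=O
F10 | step 8 | (4aR,8aR)‑3‑(2‑hydroxypropan‑2‑yl)‑5,8a‑dimethyl‑1,2,4a,7,8,8a‑hexahydronaphthalen‑2‑ol (both C2 epimers) | CC1=CCC[C@]2(C)CC(O)C(C(C)(C)O)=C[C@H]21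
F11 | step 8 | (4aR,8aR)‑3‑(2‑hydroxypropan‑2‑yl)‑5,8a‑dimethyl‑4a,7,8,8a‑tetrahydronaphthalen‑2(1H)‑one | CC1=CCC[C@]2(C)CC(=O)C(C(C)(C)O)=C[C@H]21
F12 | step 19 | (1S,2S,4aR,8aR)‑1‑(acetyloxy)‑1,4a‑dimethyl‑6‑oxo‑7‑{2‑[(triethylsilyl)oxy]propan‑2‑yl}‑1,2,3,4,4a,5,6,8a‑octahydronaphthalen‑2‑yl (2S,3R)‑2,3‑dimethyloxirane‑2‑carboxylate | CC(=O)O[C@]1(C)[C@@H](OC(=O)[C@@]2(C)O[C@@H]2C)CC[C@]3(C)CC(=O)C(C(C)(C)O[Si](CC)(CC)CC)=C[C@H]31
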